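**Plan**
1. Retrosynthesis: the 19 O-benzyl groups and two blocking bromines (C8 of units 2 and 4) are removed last; C3–OH of unit 1 comes from C3–Si; ring C of unit 1 is cut at O1–C2 and C3–C4 into an o-quinone methide (from benzhydrol 28) and Z-vinylsilane 17.
2. Further cuts: the carbinol C–C6(unit 2) bond (aryl Grignard + salicylaldehyde 9); ring C of unit 2 by the same O1–C2/C3–C4 cut; the carbinol C–C8(unit 3) bond (dimer 7 + aldehyde 11); the C4(unit 3)–C6(unit 4) bond to two epicatechin monomers.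
3. Forward order: unit 3–unit 4 dimer (4β→6), aryl addition, ring C of unit 2, Si→OH and benzylation, aryl addition, ring C of unit 1 (key), Si→OH, hydrogenolysis.
4. Enabling feature: on ring C of unit 1 the C2 aryl, the C3 hydroxyl and the C4 aryl (C4 bonded to C6 of unit 2) are all cis, the pattern of an endo adduct of a Z alkene on an E o-quinone methide; ring C of unit 2 shows the mirror-image all-cis pattern.
5. Stereochemistry: units 3 and 4 come from (−)-epicatechin (C4 of unit 3 is set trans to 3-OBn in the coupling); C2, C3 and C4 of units 2 and 1 come from the alkene geometry (2,3-cis), endo approach (2,4-cis) and the hand of the phosphoric acid; the Tamao–Fleming oxidation retains C3.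
6. Regiocontrol: C8 of unit 4 and C8 of unit 2 are blocked by bromine; the two sites to be metalated (C8 of unit 3, C6 of unit 2) are carried as iodides.

Key step: step 18

Conventions: flavan numbering within each unit; unit 1 is the top unit (C4→C6 of unit 2), then unit 2 (C4→C8 of unit 3), unit 3 (C4→C6 of unit 4) and unit 4; α is the face of the C2 aryl group of (−)-epicatechin, β the opposite face; Bn = benzyl.
Assumption: TRIP is used in each cycloaddition as the enantiomer that delivers the drawn series, 2S (unit 2) or 2R (unit 1).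
Assumption: the first halogenation of 9 goes ortho to the free hydroxyl, as is usual for 2-hydroxy-4,6-dialkoxyaryl carbonyl compounds; this regiochemistry would be confirmed before use.

**Route**

Step 1
Reactants: 1 (−)-epicatechin
Product: 2 5,7,3',4'-tetra-O-benzyl-(−)-epicatechin
Conditions: BnBr (4.2 equiv), K2CO3, DMF, 0 °C → rt
Reagents that add atoms: benzyl bromide, BrCc1ccccc1
Why: Williamson O-alkylation with a carbonate base benzylates only the four phenols and leaves the secondary 3-OH and both stereocentres untouched.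

Step 2
Reactants: 2 5,7,3',4'-tetra-O-benzyl-(−)-epicatechin
Product: 3 3,5,7,3',4'-penta-O-benzyl-(−)-epicatechin
Conditions: NaH, BnBr, DMF, 0 °C → rt
Reagents that add atoms: benzyl bromide, BrCc1ccccc1
Why: Williamson etherification of the sodium alkoxide caps the 3-OH without touching a stereocentre.

Step 3
Reactants: 3 3,5,7,3',4'-penta-O-benzyl-(−)-epicatechin
Product: 4 8-bromo-3,5,7,3',4'-penta-O-benzylepicatechin
Conditions: NBS, CH2Cl2, −78 → −20 °C
Reagents that add atoms: N-bromosuccinimide, O=C1CCC(=O)N1Br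
Why: Electrophilic aromatic bromination goes to C8, the more reactive free ring-A position of 5,7-dibenzyloxyflavans, and leaves C6 as the only nucleophilic site of the future unit 4.

Step 4
Reactants: 3 3,5,7,3',4'-penta-O-benzyl-(−)-epicatechin
Product: 5 4β-(2-ethoxyethoxy)-3,5,7,3',4'-penta-O-benzylepicatechin
Conditions: DDQ, 2-ethoxyethanol, CH2Cl2, rt
Reagents that add atoms: 2-ethoxyethanol, CCOCCO
Why: DDQ benzylic oxidation (hydride abstraction at C4, trapping of the ring-A-stabilised cation by the alcohol) installs the C4 leaving group, the alcohol entering trans to the 3-benzyloxy group.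

Step 5
Reactants: 5 4β-(2-ethoxyethoxy)-3,5,7,3',4'-penta-O-benzylepicatechin
Product: 6 8-iodo-4β-(2-ethoxyethoxy)-3,5,7,3',4'-penta-O-benzylepicatechin
Conditions: NIS, DMF, 0 °C, dark
Reagents that add atoms: N-iodosuccinimide, O=C1CCC(=O)N1I
Why: Electrophilic aromatic iodination at C8 (same site preference as in step 3) under neutral conditions caps the electrophile against self-condensation at C8 and supplies the later metalation handle.

Step 6
Reactants: 4 8-bromo-3,5,7,3',4'-penta-O-benzylepicatechin; 6 8-iodo-4β-(2-ethoxyethoxy)-3,5,7,3',4'-penta-O-benzylepicatechin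
Product: 7 dimer iodide [8-iodo-3,5,7,3',4'-penta-O-benzylepicatechin]-(4β→6)-[8-bromo-3,5,7,3',4'-penta-O-benzylepicatechin]
Conditions: 4 (4 equiv), BF3·OEt2, CH2Cl2, −78 → −20 °C
Reagents that add atoms: none
Why: Friedel–Crafts-type interflavan coupling in which BF3 ionises the C4 ether and C6 of 4 (C8 blocked by bromine, 4 in excess because the capped electrophile has a comparable C6) attacks the benzylic cation trans to the 3-benzyloxy group, setting C4 of unit 3 as 4β.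

Step 7
Reactants: 8 2,4,6-trihydroxybenzaldehyde
Product: 9 4,6-bis(benzyloxy)-2-hydroxybenzaldehyde
Conditions: BnBr (2.1 equiv), K2CO3, DMF, rt
Reagents that add atoms: benzyl bromide, BrCc1ccccc1
Why: Williamson O-benzylation takes the para hydroxyl and one ortho hydroxyl, while the hydroxyl hydrogen-bonded to the aldehyde stays free.

Step 8
Reactants: 9 4,6-bis(benzyloxy)-2-hydroxybenzaldehyde
Product: 10 4,6-bis(benzyloxy)-3-bromo-2-hydroxybenzaldehyde
Conditions: NBS, CH2Cl2, 0 °C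
Reagents that add atoms: N-bromosuccinimide, O=C1CCC(=O)N1Br
Why: Electrophilic aromatic bromination ortho to the free chelated phenol places bromine on the carbon that becomes C8 of unit 2, where it serves as a blocking group.

Step 9
Reactants: 10 4,6-bis(benzyloxy)-3-bromo-2-hydroxybenzaldehyde
Product: 11 4,6-bis(benzyloxy)-3-bromo-2-hydroxy-5-iodobenzaldehyde
Conditions: NIS, CF3CO2H (cat.), MeCN, rt
Reagents that add atoms: N-iodosuccinimide, O=C1CCC(=O)N1I
Why: Electrophilic aromatic iodination can only occur at the last free ring position, between the two benzyloxy groups, which becomes C6 of unit 2.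

Step 10
Reactants: 12 3,4-bis(benzyloxy)benzaldehyde
Product: 13 4-ethynyl-1,2-bis(benzyloxy)benzene
Conditions: dimethyl (1-diazo-2-oxopropyl)phosphonate, K2CO3, MeOH/THF, rt
Reagents that add atoms: dimethyl (1-diazo-2-oxopropyl)phosphonate, CC(=O)C(=[N+]=[N-])P(=O)(OC)OC
Why: Ohira–Bestmann (Seyferth–Gilbert) homologation converts the aryl aldehyde into the terminal alkyne under mild base.

Step 11
Reactants: 13 4-ethynyl-1,2-bis(benzyloxy)benzene
Product: 15 benzyl{[3,4-bis(benzyloxy)phenyl]ethynyl}dimethylsilane, via lithium acetylide 14 (not isolated)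
Conditions: n-BuLi, THF, −78 °C; BnMe2SiCl, −78 °C → rt
Reagents that add atoms: benzyl(chloro)dimethylsilane, C[Si](C)(Cl)Cc1ccccc1
Why: Deprotonation of the terminal alkyne and substitution at silicon by the lithium acetylide give the alkynylsilane.

Step 12
Reactants: 15 benzyl{[3,4-bis(benzyloxy)phenyl]ethynyl}dimethylsilane
Product: 17 (Z)-benzyl{2-[3,4-bis(benzyloxy)phenyl]ethenyl}dimethylsilane, via alkenylborane 16 (not isolated)
Conditions: (c-C6H11)2BH, THF, 0 °C → rt; AcOH, 50 °C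
Reagents that add atoms: none
Why: syn-Hydroboration of the alkynylsilane followed by protonolysis of the C–B bond with retention amounts to cis addition of H2 and gives the Z-vinylsilane whichever way boron adds.

Step 13
Reactants: 7 dimer iodide; 11 4,6-bis(benzyloxy)-3-bromo-2-hydroxy-5-iodobenzaldehyde
Product: 20 dimer benzhydrol (C8 of unit 3 carries CH(OH)Ar in place of iodine; Ar = 4,6-bis(benzyloxy)-3-bromo-2-hydroxy-5-iodophenyl; carbinol epimers), via sodium aryloxide 18 (not isolated), via arylmagnesium chloride 19 (not isolated)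
Conditions: 11, NaH, THF, 0 °C; 7, i-PrMgCl·LiCl, THF, −30 °C; combine, −30 °C → rt; aq. NH4Cl
Reagents that add atoms: none
Why: Iodine–magnesium exchange is far faster at the aryl iodide than at the aryl bromide, and 1,2-addition of the aryl Grignard reagent to the aldehyde of the preformed aryloxide gives the diarylcarbinol, whose configuration is irrelevant because it is erased on ionisation in step 14.

Step 14
Reactants: 20 dimer benzhydrol; 17 (Z)-benzyl{2-[3,4-bis(benzyloxy)phenyl]ethenyl}dimethylsilane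
Product: 22 trimer silane (new unit 2 ring C all cis: 2β-aryl 3β-SiMe2Bn 4β-bonded to C8 of unit 3; 2S; unit 2 carries 6-iodo 8-bromo), via o-quinone methide 21 (not isolated)
Conditions: 3,3'-bis(2,4,6-triisopropylphenyl)-1,1'-binaphthyl-2,2'-diyl hydrogen phosphate [TRIP, 10 mol%, enantiomer chosen for the 2S unit], 17 (3 equiv), 4 Å MS, toluene, −20 °C → rt
Reagents that add atoms: none
Why: Proposed new method: the chiral phosphoric acid should dehydrate 20 to the hydrogen-bonded o-quinone methide 21, whose methide carbon attacks the silicon-bearing carbon of 17 (the charge developing at C2 is benzylic to the dibenzyloxyphenyl ring and β to silicon) before the ring oxygen closes on C2 in an asynchronous endo hetero-Diels–Alder reaction, so that the Z alkene sets 2,3-cis, the endo aryl sets 2,4-cis and the acid is asked to select the face giving the 2S (2β,3β,4β) unit against any bias of units 3 and 4; the closest known reaction type is the chiral phosphoric acid catalysed [4+2] cycloaddition of in situ o-quinone methides with styrenes.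

Step 15
Reactants: 22 trimer silane
Product: 24 trimer alcohol (unit 2 C3–OH β; all cis), via silanol 23 (not isolated)
Conditions: Bu4NF, THF, 0 °C; then 30% H2O2, KHCO3, MeOH/THF, rt → 40 °C
Reagents that add atoms: hydrogen peroxide, OO
Why: Tamao–Fleming oxidation, in which fluoride cleaves the benzyl–silicon bond to the silanol and peroxide induces 1,2-migration of C3 from silicon to oxygen with retention, gives the 3β-hydroxyl cis to both aryl groups, the axial silyl group being gauche to the C2–O1 bond and so poorly placed for β-elimination.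

Step 16
Reactants: 24 trimer alcohol
Product: 25 trimer iodide (unit 2 C3–OBn; fully benzylated; 6-iodo 8-bromo on unit 2)
Conditions: NaH, BnBr, Bu4NI (cat.), DMF, 0 °C → rt
Reagents that add atoms: benzyl bromide, BrCc1ccccc1
Why: Williamson etherification of the secondary alkoxide, as for the axial 3-OH of epicatechin in step 2, leaves no acidic proton for the next metalation.

Step 17
Reactants: 25 trimer iodide; 9 4,6-bis(benzyloxy)-2-hydroxybenzaldehyde
Product: 28 trimer benzhydrol (C6 of unit 2 carries CH(OH)Ar; Ar = 4,6-bis(benzyloxy)-2-hydroxyphenyl; carbinol epimers), via sodium aryloxide 26 (not isolated), via arylmagnesium chloride 27 (not isolated)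
Conditions: 9, NaH, THF, 0 °C; 25, i-PrMgCl·LiCl, THF, −30 °C; combine, −30 °C → rt; aq. NH4Cl
Reagents that add atoms: none
Why: Chemoselective iodine–magnesium exchange at C6 of unit 2 in the presence of the two aryl bromides, then Grignard 1,2-addition to the aldehyde of the aryloxide, gives the o-hydroxybenzhydrol as a mixture of carbinol epimers that both ionise in step 18.

Step 18
Reactants: 28 trimer benzhydrol; 17 (Z)-benzyl{2-[3,4-bis(benzyloxy)phenyl]ethenyl}dimethylsilane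
Product: 30 tetramer silane (unit 1 ring C all cis: 2α-aryl 3α-SiMe2Bn 4α-bonded to C6 of unit 2; 2R), via o-quinone methide 29 (not isolated)
Conditions: 3,3'-bis(2,4,6-triisopropylphenyl)-1,1'-binaphthyl-2,2'-diyl hydrogen phosphate [TRIP, 10 mol%, enantiomer selected for the drawn configuration of unit 1], 17 (3 equiv), 4 Å MS, toluene, −20 °C → rt, slow addition of 28
Reagents that add atoms: none
Why: Proposed new method: TRIP should dehydrate the hexa-oxygenated benzhydrol 28 (either carbinol epimer) to the neutral E o-quinone methide 29, held by hydrogen bonding to the phosphate; the Z isomer, which equilibrates with it through the cation, carries the aryl group inside the heterodiene and is the poorer partner. The methide carbon (future C4) bonds to the silicon-bearing alkene carbon of 17, because the charge developing at C2 is benzylic to the 3,4-dibenzyloxyphenyl ring and β to silicon, and the ring oxygen then closes on C2, so that ring C of unit 1 forms by an asynchronous concerted hetero-[4+2] cycloaddition (C3–C4 first, O1–C2 second; six-membered closure of a 1-oxadiene onto a 2π partner). The closest known reaction type is the chiral phosphoric acid catalysed [4+2] cycloaddition of in situ o-quinone methides with styrenes, which gives 2,4-cis-2,4-diarylchromans; a β-silyl Z-styrene as masked enol and a 4-aryl methide of this size and oxygenation are not precedented. C2/C3 cis follows from suprafacial addition to the Z alkene, C2/C4 cis from endo placement of the dibenzyloxyphenyl group over the E methide, and the absolute sense (2R, 3α-Si, 4α) from the face left open in the chiral phosphate pocket, which has to override the bias of the resident all-cis unit 2. Regiochemistry rests on the aryl/silicon pair (an enol ether would put its oxygen on C2), and Friedel–Crafts capture of the methide is held back by the bromines on C8 of units 2 and 4, the flanked C6 of unit 3 and slow addition of 28, so that the 3,4-cis relation avoided by ionic interflavan couplings is obtained directly.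

Step 19
Reactants: 30 tetramer silane
Product: 32 tetramer alcohol (unit 1 C3–OH α; all cis; 19 benzyl ethers; bromine on C8 of units 2 and 4), via silanol 31 (not isolated)
Conditions: Bu4NF, THF, 0 °C; then 30% H2O2, KHCO3, MeOH/THF, rt → 40 °C
Reagents that add atoms: hydrogen peroxide, OO
Why: Tamao–Fleming oxidation (fluoride debenzylation at silicon, then peroxide-induced 1,2-shift of C3 from Si to O with retention) converts the 3α-silyl group into the 3α-hydroxyl cis to both aryl groups.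

Step 20
Reactants: 32 tetramer alcohol
Product: 33 target tetramer CNP0120618.3
Conditions: H2 (1 atm), Pd(OH)2/C, Et3N, THF/MeOH/H2O, rt
Reagents that add atoms: none
Why: Catalytic hydrogenolysis cleaves all nineteen benzyl ethers and, with Et3N present, the two aryl C–Br bonds, without touching the C2–O1 or C4–aryl bonds, so all eleven stereocentres are retained.

**Compound list**

1 | (−)-epicatechin | O[C@@H]1Cc2c(O)cc(O)cc2O[C@@H]1c1ccc(O)c(O)c1 | starting material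
2 | 5,7,3',4'-tetra-O-benzyl-(−)-epicatechin (2R,3R) | c1c(OCc9ccccc9)cc2c(c1OCc9ccccc9)C[C@@H](O)[C@@H](c1ccc(OCc9ccccc9)c(OCc9ccccc9)c1)O2 | intermediate
3 | 3,5,7,3',4'-penta-O-benzyl-(−)-epicatechin | c1c(OCc9ccccc9)cc2c(c1OCc9ccccc9)C[C@@H](OCc9ccccc9)[C@@H](c1ccc(OCc9ccccc9)c(OCc9ccccc9)c1)O2 | intermediate
4 | 8-bromo-3,5,7,3',4'-penta-O-benzylepicatechin | c1c(OCc9ccccc9)c(Br)c2c(c1OCc9ccccc9)C[C@@H](OCc9ccccc9)[C@@H](c1ccc(OCc9ccccc9)c(OCc9ccccc9)c1)O2 | intermediate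
5 | 4β-(2-ethoxyethoxy)-3,5,7,3',4'-penta-O-benzylepicatechin (2,3-cis-3,4-trans) | c1c(OCc9ccccc9)cc(OCc9ccccc9)c2c1O[C@H](c1ccc(OCc9ccccc9)c(OCc9ccccc9)c1)[C@H](OCc9ccccc9)[C@H]2OCCOCC | intermediate
6 | 8-iodo-4β-(2-ethoxyethoxy)-3,5,7,3',4'-penta-O-benzylepicatechin | Ic1c(OCc9ccccc9)cc(OCc9ccccc9)c2c1O[C@H](c1ccc(OCc9ccccc9)c(OCc9ccccc9)c1)[C@H](OCc9ccccc9)[C@H]2OCCOCC | intermediate
7 | dimer iodide [8-iodo-penta-O-benzylepicatechin]-(4β→6)-[8-bromo-penta-O-benzylepicatechin] | Ic1c(OCc9ccccc9)cc(OCc9ccccc9)c3c1O[C@H](c1ccc(OCc9ccccc9)c(OCc9ccccc9)c1)[C@H](OCc9ccccc9)[C@H]3c1c(OCc9ccccc9)c(Br)c3c(c1OCc9ccccc9)C[C@@H](OCc9ccccc9)[C@@H](c1ccc(OCc9ccccc9)c(OCc9ccccc9)c1)O3 | intermediate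
8 | 2,4,6-trihydroxybenzaldehyde | O=Cc1c(O)cc(O)cc1O | starting material
9 | 4,6-bis(benzyloxy)-2-hydroxybenzaldehyde | O=Cc1c(O)cc(OCc2ccccc2)cc1OCc2ccccc2 | intermediate
10 | 4,6-bis(benzyloxy)-3-bromo-2-hydroxybenzaldehyde | O=Cc1c(O)c(Br)c(OCc2ccccc2)cc1OCc2ccccc2 | intermediate
11 | 4,6-bis(benzyloxy)-3-bromo-2-hydroxy-5-iodobenzaldehyde | O=Cc1c(O)c(Br)c(OCc2ccccc2)c(I)c1OCc2ccccc2 | intermediate
12 | 3,4-bis(benzyloxy)benzaldehyde | O=Cc1ccc(OCc2ccccc2)c(OCc2ccccc2)c1 | starting material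
13 | 4-ethynyl-1,2-bis(benzyloxy)benzene | C#Cc1ccc(OCc2ccccc2)c(OCc2ccccc2)c1 | intermediate
14 | lithium [3,4-bis(benzyloxy)phenyl]acetylide | [Li]C#Cc1ccc(OCc2ccccc2)c(OCc2ccccc2)c1 | intermediate (not isolated)
15 | benzyl{[3,4-bis(benzyloxy)phenyl]ethynyl}dimethylsilane | C[Si](C)(Cc1ccccc1)C#Cc1ccc(OCc2ccccc2)c(OCc2ccccc2)c1 | intermediate
16 | dicyclohexyl{1-[benzyl(dimethyl)silyl]-2-[3,4-bis(benzyloxy)phenyl]ethenyl}borane (silyl and aryl cis) | C[Si](C)(Cc1ccccc1)/C(B(C2CCCCC2)C2CCCCC2)=C\c1ccc(OCc2ccccc2)c(OCc2ccccc2)c1 | intermediate (not isolated)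
17 | (Z)-benzyl{2-[3,4-bis(benzyloxy)phenyl]ethenyl}dimethylsilane | C[Si](C)(Cc1ccccc1)/C=C\c1ccc(OCc2ccccc2)c(OCc2ccccc2)c1 | intermediate
18 | sodium aryloxide of 11 | [Na+].[O-]c1c(Br)c(OCc2ccccc2)c(I)c(OCc2ccccc2)c1C=O | intermediate (not isolated)
19 | arylmagnesium chloride of the dimer (MgCl on C8 of unit 3) | Cl[Mg]c1c(OCc9ccccc9)cc(OCc9ccccc9)c3c1O[C@H](c1ccc(OCc9ccccc9)c(OCc9ccccc9)c1)[C@H](OCc9ccccc9)[C@H]3c1c(OCc9ccccc9)c(Br)c3c(c1OCc9ccccc9)C[C@@H](OCc9ccccc9)[C@@H](c1ccc(OCc9ccccc9)c(OCc9ccccc9)c1)O3 | intermediate (not isolated)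
20 | dimer benzhydrol: [4,6-bis(benzyloxy)-3-bromo-2-hydroxy-5-iodophenyl](C8 of unit 3)methanol, carbinol epimers | OC(c1c(O)c(Br)c(OCc9ccccc9)c(I)c1OCc9ccccc9)c1c(OCc9ccccc9)cc(OCc9ccccc9)c3c1O[C@H](c1ccc(OCc9ccccc9)c(OCc9ccccc9)c1)[C@H](OCc9ccccc9)[C@H]3c1c(OCc9ccccc9)c(Br)c3c(c1OCc9ccccc9)C[C@@H](OCc9ccccc9)[C@@H](c1ccc(OCc9ccccc9)c(OCc9ccccc9)c1)O3 | intermediate
21 | E o-quinone methide from 20 (methide carbon bears the unit 3 C8 aryl) | O=C1C(Br)=C(OCc9ccccc9)C(I)=C(OCc9ccccc9)/C1=C\c1c(OCc9ccccc9)cc(OCc9ccccc9)c3c1O[C@H](c1ccc(OCc9ccccc9)c(OCc9ccccc9)c1)[C@H](OCc9ccccc9)[C@H]3c1c(OCc9ccccc9)c(Br)c3c(c1OCc9ccccc9)C[C@@H](OCc9ccccc9)[C@@H](c1ccc(OCc9ccccc9)c(OCc9ccccc9)c1)O3 | intermediate (not isolated)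
22 | trimer silane: unit 2 (2S; 2β-aryl, 3β-SiMe2Bn, 4β→C8 of unit 3; 6-iodo, 8-bromo) on the unit 3–unit 4 dimer | Ic1c(OCc9ccccc9)c(Br)c2c(c1OCc9ccccc9)[C@H](c1c(OCc9ccccc9)cc(OCc9ccccc9)c3c1O[C@H](c1ccc(OCc9ccccc9)c(OCc9ccccc9)c1)[C@H](OCc9ccccc9)[C@H]3c1c(OCc9ccccc9)c(Br)c3c(c1OCc9ccccc9)C[C@@H](OCc9ccccc9)[C@@H](c1ccc(OCc9ccccc9)c(OCc9ccccc9)c1)O3)[C@H]([Si](C)(C)Cc9ccccc9)[C@H](c1ccc(OCc9ccccc9)c(OCc9ccccc9)c1)O2 | intermediate
23 | trimer silanol (3β-SiMe2OH on unit 2) | Ic1c(OCc9ccccc9)c(Br)c2c(c1OCc9ccccc9)[C@H](c1c(OCc9ccccc9)cc(OCc9ccccc9)c3c1O[C@H](c1ccc(OCc9ccccc9)c(OCc9ccccc9)c1)[C@H](OCc9ccccc9)[C@H]3c1c(OCc9ccccc9)c(Br)c3c(c1OCc9ccccc9)C[C@@H](OCc9ccccc9)[C@@H](c1ccc(OCc9ccccc9)c(OCc9ccccc9)c1)O3)[C@H]([Si](C)(C)O)[C@H](c1ccc(OCc9ccccc9)c(OCc9ccccc9)c1)O2 | intermediate (not isolated)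
24 | trimer alcohol (unit 2 3β-OH, all cis) | Ic1c(OCc9ccccc9)c(Br)c2c(c1OCc9ccccc9)[C@H](c1c(OCc9ccccc9)cc(OCc9ccccc9)c3c1O[C@H](c1ccc(OCc9ccccc9)c(OCc9ccccc9)c1)[C@H](OCc9ccccc9)[C@H]3c1c(OCc9ccccc9)c(Br)c3c(c1OCc9ccccc9)C[C@@H](OCc9ccccc9)[C@@H](c1ccc(OCc9ccccc9)c(OCc9ccccc9)c1)O3)[C@H](O)[C@H](c1ccc(OCc9ccccc9)c(OCc9ccccc9)c1)O2 | intermediate
25 | trimer iodide (unit 2 3β-OBn; 6-iodo, 8-bromo on unit 2; 8-bromo on unit 4) | Ic1c(OCc9ccccc9)c(Br)c2c(c1OCc9ccccc9)[C@H](c1c(OCc9ccccc9)cc(OCc9ccccc9)c3c1O[C@H](c1ccc(OCc9ccccc9)c(OCc9ccccc9)c1)[C@H](OCc9ccccc9)[C@H]3c1c(OCc9ccccc9)c(Br)c3c(c1OCc9ccccc9)C[C@@H](OCc9ccccc9)[C@@H](c1ccc(OCc9ccccc9)c(OCc9ccccc9)c1)O3)[C@H](OCc9ccccc9)[C@H](c1ccc(OCc9ccccc9)c(OCc9ccccc9)c1)O2 | intermediate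
26 | sodium aryloxide of 9 | [Na+].[O-]c1cc(OCc2ccccc2)cc(OCc2ccccc2)c1C=O | intermediate (not isolated)
27 | arylmagnesium chloride of the trimer (MgCl on C6 of unit 2) | Cl[Mg]c1c(OCc9ccccc9)c(Br)c2c(c1OCc9ccccc9)[C@H](c1c(OCc9ccccc9)cc(OCc9ccccc9)c3c1O[C@H](c1ccc(OCc9ccccc9)c(OCc9ccccc9)c1)[C@H](OCc9ccccc9)[C@H]3c1c(OCc9ccccc9)c(Br)c3c(c1OCc9ccccc9)C[C@@H](OCc9ccccc9)[C@@H](c1ccc(OCc9ccccc9)c(OCc9ccccc9)c1)O3)[C@H](OCc9ccccc9)[C@H](c1ccc(OCc9ccccc9)c(OCc9ccccc9)c1)O2 | intermediate (not isolated)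
28 | trimer benzhydrol: [4,6-bis(benzyloxy)-2-hydroxyphenyl](C6 of unit 2)methanol, carbinol epimers | OC(c1c(O)cc(OCc9ccccc9)cc1OCc9ccccc9)c1c(OCc9ccccc9)c(Br)c2c(c1OCc9ccccc9)[C@H](c1c(OCc9ccccc9)cc(OCc9ccccc9)c3c1O[C@H](c1ccc(OCc9ccccc9)c(OCc9ccccc9)c1)[C@H](OCc9ccccc9)[C@H]3c1c(OCc9ccccc9)c(Br)c3c(c1OCc9ccccc9)C[C@@H](OCc9ccccc9)[C@@H](c1ccc(OCc9ccccc9)c(OCc9ccccc9)c1)O3)[C@H](OCc9ccccc9)[C@H](c1ccc(OCc9ccccc9)c(OCc9ccccc9)c1)O2 | intermediate
29 | E o-quinone methide from 28 (methide carbon bears the unit 2 C6 aryl) | O=C1C=C(OCc9ccccc9)C=C(OCc9ccccc9)/C1=C\c1c(OCc9ccccc9)c(Br)c2c(c1OCc9ccccc9)[C@H](c1c(OCc9ccccc9)cc(OCc9ccccc9)c3c1O[C@H](c1ccc(OCc9ccccc9)c(OCc9ccccc9)c1)[C@H](OCc9ccccc9)[C@H]3c1c(OCc9ccccc9)c(Br)c3c(c1OCc9ccccc9)C[C@@H](OCc9ccccc9)[C@@H](c1ccc(OCc9ccccc9)c(OCc9ccccc9)c1)O3)[C@H](OCc9ccccc9)[C@H](c1ccc(OCc9ccccc9)c(OCc9ccccc9)c1)O2 | intermediate (not isolated)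
30 | tetramer silane: unit 1 (2R; 2α-aryl, 3α-SiMe2Bn, 4α→C6 of unit 2) on the trimer | c9ccccc9COc1cc(OCc9ccccc9)c2c(c1)O[C@H](c1ccc(OCc9ccccc9)c(OCc9ccccc9)c1)[C@H]([Si](C)(C)Cc9ccccc9)[C@@H]2c1c(OCc9ccccc9)c(Br)c2c(c1OCc9ccccc9)[C@H](c1c(OCc9ccccc9)cc(OCc9ccccc9)c3c1O[C@H](c1ccc(OCc9ccccc9)c(OCc9ccccc9)c1)[C@H](OCc9ccccc9)[C@H]3c1c(OCc9ccccc9)c(Br)c3c(c1OCc9ccccc9)C[C@@H](OCc9ccccc9)[C@@H](c1ccc(OCc9ccccc9)c(OCc9ccccc9)c1)O3)[C@H](OCc9ccccc9)[C@H](c1ccc(OCc9ccccc9)c(OCc9ccccc9)c1)O2 | intermediate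
31 | tetramer silanol (3α-SiMe2OH on unit 1) | c9ccccc9COc1cc(OCc9ccccc9)c2c(c1)O[C@H](c1ccc(OCc9ccccc9)c(OCc9ccccc9)c1)[C@H]([Si](C)(C)O)[C@@H]2c1c(OCc9ccccc9)c(Br)c2c(c1OCc9ccccc9)[C@H](c1c(OCc9ccccc9)cc(OCc9ccccc9)c3c1O[C@H](c1ccc(OCc9ccccc9)c(OCc9ccccc9)c1)[C@H](OCc9ccccc9)[C@H]3c1c(OCc9ccccc9)c(Br)c3c(c1OCc9ccccc9)C[C@@H](OCc9ccccc9)[C@@H](c1ccc(OCc9ccccc9)c(OCc9ccccc9)c1)O3)[C@H](OCc9ccccc9)[C@H](c1ccc(OCc9ccccc9)c(OCc9ccccc9)c1)O2 | intermediate (not isolated)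
32 | tetramer alcohol (unit 1 3α-OH, all cis; 19 benzyl ethers; 8-bromo on units 2 and 4) | c9ccccc9COc1cc(OCc9ccccc9)c2c(c1)O[C@H](c1ccc(OCc9ccccc9)c(OCc9ccccc9)c1)[C@H](O)[C@@H]2c1c(OCc9ccccc9)c(Br)c2c(c1OCc9ccccc9)[C@H](c1c(OCc9ccccc9)cc(OCc9ccccc9)c3c1O[C@H](c1ccc(OCc9ccccc9)c(OCc9ccccc9)c1)[C@H](OCc9ccccc9)[C@H]3c1c(OCc9ccccc9)c(Br)c3c(c1OCc9ccccc9)C[C@@H](OCc9ccccc9)[C@@H](c1ccc(OCc9ccccc9)c(OCc9ccccc9)c1)O3)[C@H](OCc9ccccc9)[C@H](c1ccc(OCc9ccccc9)c(OCc9ccccc9)c1)O2 | intermediate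
33 | target tetramer CNP0120618.3 | Oc1cc(O)c2c(c1)O[C@H](c1ccc(O)c(O)c1)[C@H](O)[C@@H]2c1c(O)cc2c(c1O)[C@H](c1c(O)cc(O)c3c1O[C@H](c1ccc(O)c(O)c1)[C@H](O)[C@H]3c1c(O)cc3c(c1O)C[C@@H](O)[C@@H](c1ccc(O)c(O)c1)O3)[C@H](O)[C@H](c1ccc(O)c(O)c1)O2 | target

**Totals and risks**

Total step count: 20 (six on the epicatechin line to 7, three to aldehyde 11, three to vinylsilane 17, eight from 7 to 33).
Longest linear sequence: 13 steps (1, 2, 4, 5, 6, 13, 14, 15, 16, 17, 18, 19, 20).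

Three steps most likely to fail:

Step 18 (Proposed new method). The methide carbon, flanked by four ortho oxygen substituents, may not engage the alkene. Exo or wrong-face approach may erode the all-cis result. The vinylsilane may protodesilylate, or the methide may be consumed by Friedel–Crafts self-condensation through the free positions of its phenol ring. Fallback by known chemistry, setting out from 25 and 3 and returning at 33: oxidation of 3 with DDQ in wet CH2Cl2 should give 4β-hydroxy-3,5,7,3',4'-penta-O-benzylepicatechin F1, and Dess–Martin periodinane then the 2,3-cis flavan-4-one F2. The arylmagnesium chloride 27, made from 25 as in step 17 and activated with LaCl3·2LiCl, is added to F2 to give the tertiary C4 carbinol F3. Ionic reduction (Bu3SnH, CF3CO2H, CH2Cl2) should deliver hydride to the C4 cation from the β face, anti to the 2α-aryl and 3α-benzyloxy groups, so that unit 2 ends 4α and the all-cis icosa-O-benzyl tetramer F4 results. Hydrogenolysis as in step 20 then gives 33.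

Step 14 (Proposed new method). The fully substituted, very hindered methide may ionise without cycloaddition. The chiral acid may fail to override the facial bias of units 3 and 4. Endo/exo control may be lost. Fallback by known chemistry, setting out from 20 and alkyne 13 and returning at 24: acid-catalysed [4+2] reaction of the o-quinone methide from 20 with arylacetylene 13 should give the 2,4-diaryl-4H-chromene F5; only C4 is new, and its epimers are separated or biased with a chiral phosphoric acid. Hydroboration–oxidation (BH3·THF, then NaBO3·4H2O) adds anti to the C4 aryl group and gives the 2,4-cis-3-trans alcohol F6. Dess–Martin oxidation gives the flavan-3-one F7, and LiBH(s-Bu)3 attacks from the equatorial direction to give the axial, all-cis alcohol 24.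

Step 19. Fluoride may trigger β-elimination across C3–C2–O1 and open ring C, or the oxidation of the hindered secondary silane may stall; the same hazard applies to step 15. Fallback setting out from 28 and alkyne 13 and returning at 32, with boron replacing silicon as the masked hydroxyl: rhodium-catalysed trans-hydroboration of 13 ([Rh(cod)Cl]2, P(i-Pr)3, Et3N, pinacolborane) gives the (Z)-alkenylboronate F8. Cycloaddition of F8 under the conditions of step 18 should give the C3-boryl tetramer F9 with the same aryl-controlled regiochemistry; this cycloaddition is itself unprecedented. NaBO3·4H2O in THF/H2O then oxidises C–B to C–OH with retention, without fluoride, to give 32.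

**Further compounds**

F1 | step 18 | 4β-hydroxy-3,5,7,3',4'-penta-O-benzylepicatechin | c1c(OCc9ccccc9)cc(OCc9ccccc9)c2c1O[C@H](c1ccc(OCc9ccccc9)c(OCc9ccccc9)c1)[C@H](OCc9ccccc9)[C@H]2O
F2 | step 18 | 2,3-cis-3,5,7-tris(benzyloxy)-2-[3,4-bis(benzyloxy)phenyl]chroman-4-one (C2 and C3 as in epicatechin) | c1c(OCc9ccccc9)cc(OCc9ccccc9)c2c1O[C@H](c1ccc(OCc9ccccc9)c(OCc9ccccc9)c1)[C@H](OCc9ccccc9)C2=O
F3 | step 18 | tertiary carbinol: unit 1 C4 bears OH and C6 of unit 2 of the trimer (C4 configuration undefined, lost on ionisation) | c9ccccc9COc1cc(OCc9ccccc9)c2c(c1)O[C@H](c1ccc(OCc9ccccc9)c(OCc9ccccc9)c1)[C@H](OCc9ccccc9)C2(O)c1c(OCc9ccccc9)c(Br)c2c(c1OCc9ccccc9)[C@H](c1c(OCc9ccccc9)cc(OCc9ccccc9)c3c1O[C@H](c1ccc(OCc9ccccc9)c(OCc9ccccc9)c1)[C@H](OCc9ccccc9)[C@H]3c1c(OCc9ccccc9)c(Br)c3c(c1OCc9ccccc9)C[C@@H](OCc9ccccc9)[C@@H](c1ccc(OCc9ccccc9)c(OCc9ccccc9)c1)O3)[C@H](OCc9ccccc9)[C@H](c1ccc(OCc9ccccc9)c(OCc9ccccc9)c1)O2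
F4 | step 18 | icosa-O-benzyl tetramer (unit 1 3α-OBn, 4α-linked, all cis; 8-bromo on units 2 and 4) | c9ccccc9COc1cc(OCc9ccccc9)c2c(c1)O[C@H](c1ccc(OCc9ccccc9)c(OCc9ccccc9)c1)[C@H](OCc9ccccc9)[C@@H]2c1c(OCc9ccccc9)c(Br)c2c(c1OCc9ccccc9)[C@H](c1c(OCc9ccccc9)cc(OCc9ccccc9)c3c1O[C@H](c1ccc(OCc9ccccc9)c(OCc9ccccc9)c1)[C@H](OCc9ccccc9)[C@H]3c1c(OCc9ccccc9)c(Br)c3c(c1OCc9ccccc9)C[C@@H](OCc9ccccc9)[C@@H](c1ccc(OCc9ccccc9)c(OCc9ccccc9)c1)O3)[C@H](OCc9ccccc9)[C@H](c1ccc(OCc9ccccc9)c(OCc9ccccc9)c1)O2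
F5 | step 14 | trimer 4H-chromene (unit 2 C2=C3, 4β-linked to C8 of unit 3; 6-iodo, 8-bromo) | Ic1c(OCc9ccccc9)c(Br)c2c(c1OCc9ccccc9)[C@H](c1c(OCc9ccccc9)cc(OCc9ccccc9)c3c1O[C@H](c1ccc(OCc9ccccc9)c(OCc9ccccc9)c1)[C@H](OCc9ccccc9)[C@H]3c1c(OCc9ccccc9)c(Br)c3c(c1OCc9ccccc9)C[C@@H](OCc9ccccc9)[C@@H](c1ccc(OCc9ccccc9)c(OCc9ccccc9)c1)O3)C=C(c1ccc(OCc9ccccc9)c(OCc9ccccc9)c1)O2
F6 | step 14 | trimer 3α-alcohol (unit 2: 2β-aryl, 3α-OH, 4β-linked) | Ic1c(OCc9ccccc9)c(Br)c2c(c1OCc9ccccc9)[C@H](c1c(OCc9ccccc9)cc(OCc9ccccc9)c3c1O[C@H](c1ccc(OCc9ccccc9)c(OCc9ccccc9)c1)[C@H](OCc9ccccc9)[C@H]3c1c(OCc9ccccc9)c(Br)c3c(c1OCc9ccccc9)C[C@@H](OCc9ccccc9)[C@@H](c1ccc(OCc9ccccc9)c(OCc9ccccc9)c1)O3)[C@@H](O)[C@H](c1ccc(OCc9ccccc9)c(OCc9ccccc9)c1)O2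
F7 | step 14 | trimer flavan-3-one (unit 2: 2β-aryl, C3 ketone, 4β-linked) | Ic1c(OCc9ccccc9)c(Br)c2c(c1OCc9ccccc9)[C@H](c1c(OCc9ccccc9)cc(OCc9ccccc9)c3c1O[C@H](c1ccc(OCc9ccccc9)c(OCc9ccccc9)c1)[C@H](OCc9ccccc9)[C@H]3c1c(OCc9ccccc9)c(Br)c3c(c1OCc9ccccc9)C[C@@H](OCc9ccccc9)[C@@H](c1ccc(OCc9ccccc9)c(OCc9ccccc9)c1)O3)C(=O)[C@H](c1ccc(OCc9ccccc9)c(OCc9ccccc9)c1)O2
F8 | step 19 | (Z)-2-{2-[3,4-bis(benzyloxy)phenyl]ethenyl}-4,4,5,5-tetramethyl-1,3,2-dioxaborolane | CC1(C)OB(/C=C\c2ccc(OCc3ccccc3)c(OCc3ccccc3)c2)OC1(C)C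
F9 | step 19 | tetramer boronate (unit 1: 2α-aryl, 3α-pinacolboryl, 4α-linked) | c9ccccc9COc1cc(OCc9ccccc9)c2c(c1)O[C@H](c1ccc(OCc9ccccc9)c(OCc9ccccc9)c1)[C@H](B4OC(C)(C)C(C)(C)O4)[C@@H]2c1c(OCc9ccccc9)c(Br)c2c(c1OCc9ccccc9)[C@H](c1c(OCc9ccccc9)cc(OCc9ccccc9)c3c1O[C@H](c1ccc(OCc9ccccc9)c(OCc9ccccc9)c1)[C@H](OCc9ccccc9)[C@H]3c1c(OCc9ccccc9)c(Br)c3c(c1OCc9ccccc9)C[C@@H](OCc9ccccc9)[C@@H](c1ccc(OCc9ccccc9)c(OCc9ccccc9)c1)O3)[C@H](OCc9ccccc9)[C@H](c1ccc(OCc9ccccc9)c(OCc9ccccc9)c1)O2
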